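**Strategy.** The route rests on disconnecting ring B at C8–C9. One samarium diiodide ketyl–olefin cyclisation joins the C8 methyl ketone carbon to C9 of an (E)-enoate, closing ring B and setting C8 and C9 together. It exploits ring A: quaternary C4 and C10, each with an axial methyl and an equatorial arm, flank C5, so both reacting chains are held equatorial and only the trans-decalin chair can form. That pseudo-mirror ring A is bought from dehydroabietic acid with the roles of C4 and C10 exchanged (ent series). The precursor is a ring A cyclohexane carrying the C10 tert-butyl enoate, the C4 methyl ester (C18) and, on C5, the 6-silyloxy methyl ketone chain.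

Key step: step 14

Remarks on the chemistry assumed:
- Numbering: compounds 1–9 carry abietane numbers. From 10 on the ent-labdane numbers of the target are used (old C4 = new C10, old C10 = new C4, old C18 = new C9, old C9 = new C18; C5–C8 unchanged).
- C6 of the target is R with its oxygen equatorial on ring B. On the abietane this is the axial 6β-hydroxyl, so it is made by hydride reduction of the 6-ketone from the α-face.
- The enoate is carried as a tert-butyl ester and the new C8 hydroxyl is silylated before C12 is activated. An 8-hydroxy 12-iodide (or sulfonate) would close to the 8,12-cyclic ether, and a methyl ester could lactonise onto O8.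
- The 6-acetate is put on last with O18 temporarily silylated. This avoids relying on selective cleavage of a neopentyl primary acetate beside a secondary one, where 1,3-acyl migration threatens.
- Compound 3 is a mixture of C7 epimers; C7 becomes sp2 in step 3.

**Step 1**
Reactants: 1 dehydroabietic acid
Product: 2 7-oxodehydroabietic acid
Conditions: CrO3, AcOH/H2O, 50 °C
Reagents that add atoms: chromium trioxide, O=[Cr](=O)=O
Why: Chromic acid benzylic oxidation should attack the ring B methylene C7, the only secondary benzylic site (the isopropyl methine can at most be hydroxylated), and no stereocentre is touched.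

**Step 2**
Reactants: 2 7-oxodehydroabietic acid
Product: 3 abieta-8,11,13-triene-7,18-diol (C7 epimers)
Conditions: LiAlH4, THF, reflux
Reagents that add atoms: none
Why: Hydride reduction with LiAlH4 should take the acid to the primary alcohol and the aryl ketone to the benzylic alcohol in one operation; the C7 configuration is irrelevant because C7 is planarised next.

**Step 3**
Reactants: 3 abieta-8,11,13-triene-7,18-diol
Product: 4 abieta-6,8,11,13-tetraen-18-ol
Conditions: TsOH·H2O (cat.), toluene, reflux, Dean–Stark
Reagents that add atoms: none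
Why: Acid-catalysed E1 dehydration through the alkyl-stabilised benzylic cation should give the styrene-type C6=C7 alkene, while the neopentyl primary alcohol does not ionise.

**Step 4**
Reactants: 4 abieta-6,8,11,13-tetraen-18-ol
Product: 5 abieta-6,8,11,13-tetraen-18-yl acetate
Conditions: Ac2O, pyridine, DMAP (cat.), CH2Cl2, rt
Reagents that add atoms: acetic anhydride, CC(=O)OC(C)=O
Why: DMAP-catalysed acylation should mask the primary alcohol as an ester that is inert to the peracid, Lewis acid and RuO4 steps ahead.

**Step 5**
Reactants: 5 abieta-6,8,11,13-tetraen-18-yl acetate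
Product: 6 6α,7α-epoxyabieta-8,11,13-trien-18-yl acetate
Conditions: mCPBA, NaHCO3, CH2Cl2/H2O, 0 °C
Reagents that add atoms: 3-chloroperoxybenzoic acid, OOC(=O)c1cccc(Cl)c1
Why: Prilezhaev epoxidation of the electron-rich styrene-type alkene should occur from the α-face opposite the axial C10 methyl, with bicarbonate preventing acid opening; the epoxide configuration is erased in the next step.

**Step 6**
Reactants: 6 6α,7α-epoxyabieta-8,11,13-trien-18-yl acetate
Product: 8 (6R)-6β-hydroxyabieta-8,11,13-trien-18-yl acetate, via 6-oxoabieta-8,11,13-trien-18-yl acetate 7 (not isolated)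
Conditions: ZnI2 (cat.), toluene, rt; then NaBH4, EtOH, 0 °C
Reagents that add atoms: none
Why: Meinwald rearrangement (benzylic C7–O ionisation, then 1,2-hydride shift from C6) should give the 6-ketone, and borohydride then attacks from the α-face because the β-face is blocked by the syn-axial methyls on C4 and C10, setting the axial 6β (6R) alcohol.

**Step 7**
Reactants: 8 (6R)-6β-hydroxyabieta-8,11,13-trien-18-yl acetate
Product: 9 (6R)-6β-(tert-butyldimethylsilyloxy)abieta-8,11,13-trien-18-yl acetate
Conditions: TBSOTf, 2,6-lutidine, CH2Cl2, 0 → 40 °C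
Reagents that add atoms: tert-butyldimethylsilyl triflate, CC(C)(C)[Si](C)(C)OS(=O)(=O)C(F)(F)F
Why: Silylation with a silyl triflate is the strongest standard way to cap a hindered axial secondary hydroxyl and gives an ether that survives RuO4, Grignard reagents and SmI2; O-silylation leaves C6 unchanged.

**Step 8**
Reactants: 9 (6R)-6β-(tert-butyldimethylsilyloxy)abieta-8,11,13-trien-18-yl acetate
Product: 10 ring A seco-diacid (C10: CH3 and CH2OAc; C4: CH3 and CO2H; C5: CH(OTBS)CH2CO2H)
Conditions: RuCl3·xH2O (cat.), NaIO4, CCl4/MeCN/H2O, rt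
Reagents that add atoms: sodium periodate, [Na+].[O-]I(=O)(=O)=O; water, O
Why: RuO4 generated in situ should degrade the alkylbenzene ring oxidatively (RuCl3/NaIO4 arene-to-carboxylic-acid cleavage), leaving its two substituted carbons as the C8 and C18 carboxyl groups while the silyl ether, the acetate and all stereocentres are untouched.

**Step 9**
Reactants: 10 ring A seco-diacid
Product: 11 seco-dimethyl ester
Conditions: TMSCHN2, toluene/MeOH, 0 °C → rt
Reagents that add atoms: (trimethylsilyl)diazomethane, C[Si](C)(C)C=[N+]=[N-]
Why: Diazoalkane O-methylation proceeds at the carboxylate oxygen, so it should esterify the hindered tertiary C18 acid as readily as the primary one.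

**Step 10**
Reactants: 11 seco-dimethyl ester
Product: 12 hydroxy Weinreb amide (C10: CH2OH; C4: CO2Me; chain CH(OTBS)CH2C(O)N(OMe)Me)
Conditions: MeNHOMe·HCl, i-PrMgCl, THF, −20 → 0 °C
Reagents that add atoms: N,O-dimethylhydroxylamine hydrochloride, CNOC.Cl
Why: Magnesium amide aminolysis (Weinreb amide formation) should convert only the unhindered CH2CO2Me, since the α-quaternary C18 ester is inert, and it cleaves the acetate in the same pot to free the C9 carbinol needed next.

**Step 11**
Reactants: 12 hydroxy Weinreb amide
Product: 13 aldehyde Weinreb amide (C10: CHO)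
Conditions: Dess–Martin periodinane, NaHCO3, CH2Cl2, rt
Reagents that add atoms: none
Why: Dess–Martin oxidation should take the neopentyl primary alcohol to an aldehyde that cannot enolise or epimerise because its α-carbon C10 is quaternary.

**Step 12**
Reactants: 13 aldehyde Weinreb amide; 14 tert-butyl diethylphosphonoacetate
Product: 15 enoate Weinreb amide (C10: (E)-CH=CH–CO2t-Bu)
Conditions: NaH, THF, 0 °C → rt
Reagents that add atoms: none
Why: Horner–Wadsworth–Emmons olefination with a stabilised phosphonate anion should give the (E)-enoate (C9=C11) selectively, and doing it before the ketone exists removes any aldol or Michael side reaction of a methyl ketone.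

**Step 13**
Reactants: 15 enoate Weinreb amide
Product: 16 keto enoate (cyclisation precursor; C10: (E)-CH=CH–CO2t-Bu; C4: CO2Me; C5: CH(OTBS)CH2COCH3)
Conditions: MeMgBr, THF, −20 → 0 °C
Reagents that add atoms: methylmagnesium bromide, C[Mg]Br
Why: Weinreb ketone synthesis stops at the chelated tetrahedral adduct, so the β-silyloxy methyl ketone is released only on work-up, while the β-neopentyl tert-butyl enoate and the hindered C18 ester are far slower towards the Grignard reagent.

**Step 14**
Reactants: 16 keto enoate
Product: 17 tert-butyl methyl (6R)-6-(tert-butyldimethylsilyloxy)-8-hydroxy-13,14,15,16-tetranor-ent-labdane-12,18-dioate (ring B closed)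
Conditions: SmI2 (2.5 equiv), HMPA, t-BuOH (2 equiv), THF, −78 → 0 °C
Reagents that add atoms: none
Why: A first electron from SmI2 gives the samarium ketyl at C8, which adds as a carbon radical to the enoate β-carbon C9; a second electron reduces the α-ester radical at C11 to the samarium enolate, which t-BuOH protonates. This is the known SmI2 ketyl–olefin reductive cyclisation of a ketone onto an α,β-unsaturated ester. Ring B closes in the 6-exo-trig mode through a chair whose C5 and C10 corners are fixed by ring A, so only the trans-decalin can result. C9 is set by that chair, which keeps the enoate arm (C11) equatorial and leaves H9 axial; C8 is set by the HMPA-solvated O–Sm group, far larger than methyl, taking the equatorial site away from the axial C10 methyl, so the C8 methyl goes axial, O8 ends trans-diequatorial to C11, and the C6 silyloxy group sits equatorial as well. The step needs ketyl formation to win over enoate reduction and pinacol coupling (secured by HMPA-accelerated ketone reduction at −78 °C, dilution and the proton source) and a free tertiary alcohol afterwards (secured by the tert-butyl ester, which the trivalent samarium alkoxide should not attack to form the 8,12-lactone).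

**Step 15**
Reactants: 17 hydroxy diester
Product: 18 C8 triethylsilyl ether of 17
Conditions: TESOTf, 2,6-lutidine, CH2Cl2, −78 → −20 °C
Reagents that add atoms: triethylsilyl triflate, CC[Si](CC)(CC)OS(=O)(=O)C(F)(F)F
Why: Silyl triflate silylation should cap the tertiary C8 hydroxyl, the only free OH, so that no oxygen nucleophile sits 1,4 to C12 when it is activated; the low temperature spares the tert-butyl ester.

**Step 16**
Reactants: 18 bis-silyl diester
Product: 19 (6R)-6-(tert-butyldimethylsilyloxy)-8-(triethylsilyloxy)-13,14,15,16-tetranor-ent-labdane-12,18-diol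
Conditions: LiAlH4, THF, 0 °C → reflux
Reagents that add atoms: none
Why: LiAlH4 reduction should convert both the tert-butyl ester and the hindered methyl ester into the C12 and C18 primary alcohols, and silyl ethers are inert to it.

**Step 17**
Reactants: 19 12,18-diol
Product: 20 (6R)-12-iodo-6-(tert-butyldimethylsilyloxy)-8-(triethylsilyloxy)-13,14,15,16-tetranor-ent-labdan-18-ol
Conditions: I2, PPh3, imidazole, CH2Cl2, 0 °C
Reagents that add atoms: iodine, II
Why: Appel-type iodination needs SN2 attack of iodide on the alkoxyphosphonium ion, which should be fast only at the unhindered C12 and blocked at the neopentyl C18 carbinol, which is returned on work-up.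

**Step 18**
Reactants: 20 12-iodide; 21 chloroprene
Product: 23 ent-6α-(tert-butyldimethylsilyloxy)-8α-(triethylsilyloxy)labda-13(16),14-dien-18-ol, via buta-1,3-dien-2-ylmagnesium chloride 22 (not isolated)
Conditions: 21, Mg, ZnCl2 (cat.), BrCH2CH2Br (cat.), THF, reflux; then 20, Li2CuCl4 (cat.), THF, −20 → 0 °C
Reagents that add atoms: none
Why: Copper-catalysed (Kochi-type) cross-coupling of a primary alkyl iodide with an alkenyl Grignard reagent should form C12–C13 and deliver the 2-substituted butadiene; one extra equivalent of 22 is spent on the C18 hydroxyl and no stereocentre is involved.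

**Step 19**
Reactants: 23 bis-silyl dienol
Product: 24 ent-labda-13(16),14-diene-6α,8α,18-triol
Conditions: Bu4NF, THF, rt → 50 °C
Reagents that add atoms: none
Why: Fluoride-induced desilylation, driven by the Si–F bond, should remove both the secondary tert-butyldimethylsilyl and the tertiary triethylsilyl ether without touching the diene.

**Step 20**
Reactants: 24 triol
Product: 25 ent-18-(tert-butyldimethylsilyloxy)labda-13(16),14-diene-6α,8α-diol
Conditions: TBSCl (1.1 equiv), imidazole, DMF, 0 °C
Reagents that add atoms: tert-butyldimethylsilyl chloride, CC(C)(C)[Si](C)(C)Cl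
Why: Sterically controlled silylation should select the primary C18 hydroxyl over the secondary C6 and tertiary C8 hydroxyls.

**Step 21**
Reactants: 25 18-silyl ether
Product: 26 ent-6α-acetoxy-18-(tert-butyldimethylsilyloxy)labda-13(16),14-dien-8α-ol
Conditions: Ac2O, pyridine, DMAP (cat.), rt
Reagents that add atoms: acetic anhydride, CC(=O)OC(C)=O
Why: DMAP-catalysed acylation should esterify the equatorial secondary C6 hydroxyl, while the hindered tertiary C8 hydroxyl does not react under these mild conditions.

**Step 22**
Reactants: 26 6-acetate 18-silyl ether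
Product: 27 ent-6α-acetoxylabda-13(16),14-diene-8α,18-diol (target)
Conditions: HF·pyridine, pyridine, THF, 0 °C → rt
Reagents that add atoms: none
Why: Buffered acidic fluoride desilylation frees the primary C18 hydroxyl without generating an alkoxide, so the 6-acetate should not migrate to O18, and the diene and tertiary alcohol tolerate it.

**Compound list**

1 | (+)-dehydroabietic acid (abieta-8,11,13-trien-18-oic acid; CO2H equatorial on C4, C4 and C10 methyls axial and cis, H5 trans to them) | OC(=O)[C@]1(C)CCC[C@](C)(c2ccc(C(C)C)cc23)[C@H]1CC3 | starting material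
2 | 7-oxodehydroabietic acid | OC(=O)[C@]1(C)CCC[C@](C)(c2ccc(C(C)C)cc23)[C@H]1CC3=O | intermediate
3 | abieta-8,11,13-triene-7,18-diol (C7 epimers) | OC[C@]1(C)CCC[C@](C)(c2ccc(C(C)C)cc23)[C@H]1CC3O | intermediate
4 | abieta-6,8,11,13-tetraen-18-ol | OC[C@]1(C)CCC[C@](C)(c2ccc(C(C)C)cc23)[C@H]1C=C3 | intermediate
5 | abieta-6,8,11,13-tetraen-18-yl acetate | CC(=O)OC[C@]1(C)CCC[C@](C)(c2ccc(C(C)C)cc23)[C@H]1C=C3 | intermediate
6 | 6α,7α-epoxyabieta-8,11,13-trien-18-yl acetate | CC(=O)OC[C@]1(C)CCC[C@](C)(c2ccc(C(C)C)cc23)[C@H]1[C@H]4O[C@H]43 | intermediate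
7 | 6-oxoabieta-8,11,13-trien-18-yl acetate (not isolated) | CC(=O)OC[C@]1(C)CCC[C@](C)(c2ccc(C(C)C)cc23)[C@H]1C(=O)C3 | intermediate
8 | (6R)-6β-hydroxyabieta-8,11,13-trien-18-yl acetate | CC(=O)OC[C@]1(C)CCC[C@](C)(c2ccc(C(C)C)cc23)[C@H]1[C@H](O)C3 | intermediate
9 | (6R)-6β-(tert-butyldimethylsilyloxy)abieta-8,11,13-trien-18-yl acetate | CC(=O)OC[C@]1(C)CCC[C@](C)(c2ccc(C(C)C)cc23)[C@H]1[C@H](O[Si](C)(C)C(C)(C)C)C3 | intermediate
10 | (6R)-9-acetoxy-6-(tert-butyldimethylsilyloxy)-11,12,13,14,15,16,17-heptanor-8,9-seco-ent-labdane-8,18-dioic acid | CC(=O)OC[C@]1(C)CCC[C@](C)(C(=O)O)[C@H]1[C@H](O[Si](C)(C)C(C)(C)C)CC(=O)O | intermediate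
11 | dimethyl ester of 10 | CC(=O)OC[C@]1(C)CCC[C@](C)(C(=O)OC)[C@H]1[C@H](O[Si](C)(C)C(C)(C)C)CC(=O)OC | intermediate
12 | hydroxy Weinreb amide (C9 carbinol free, C18 methyl ester, C8 N-methoxy-N-methylamide) | OC[C@]1(C)CCC[C@](C)(C(=O)OC)[C@H]1[C@H](O[Si](C)(C)C(C)(C)C)CC(=O)N(C)OC | intermediate
13 | aldehyde Weinreb amide (C9 aldehyde) | O=C[C@]1(C)CCC[C@](C)(C(=O)OC)[C@H]1[C@H](O[Si](C)(C)C(C)(C)C)CC(=O)N(C)OC | intermediate
14 | tert-butyl diethylphosphonoacetate | CCOP(=O)(OCC)CC(=O)OC(C)(C)C | starting material
15 | enoate Weinreb amide ((E)-C9=C11 tert-butyl ester) | CC(C)(C)OC(=O)/C=C/[C@]1(C)CCC[C@](C)(C(=O)OC)[C@H]1[C@H](O[Si](C)(C)C(C)(C)C)CC(=O)N(C)OC | intermediate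
16 | keto enoate, cyclisation precursor ((E)-C9=C11 tert-butyl ester, C18 methyl ester, (6R)-silyloxy, C8 methyl ketone) | CC(C)(C)OC(=O)/C=C/[C@]1(C)CCC[C@](C)(C(=O)OC)[C@H]1[C@H](O[Si](C)(C)C(C)(C)C)CC(C)=O | intermediate
17 | tert-butyl methyl (6R)-6-(tert-butyldimethylsilyloxy)-8-hydroxy-13,14,15,16-tetranor-ent-labdane-12,18-dioate (O8 and C11 trans-diequatorial, C8 methyl axial) | CC(C)(C)OC(=O)C[C@H]1[C@]2(C)CCC[C@](C)(C(=O)OC)[C@H]2[C@H](O[Si](C)(C)C(C)(C)C)C[C@]1(C)O | intermediate
18 | C8 triethylsilyl ether of 17 | CC(C)(C)OC(=O)C[C@H]1[C@]2(C)CCC[C@](C)(C(=O)OC)[C@H]2[C@H](O[Si](C)(C)C(C)(C)C)C[C@]1(C)O[Si](CC)(CC)CC | intermediate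
19 | (6R)-6-(tert-butyldimethylsilyloxy)-8-(triethylsilyloxy)-13,14,15,16-tetranor-ent-labdane-12,18-diol | OCC[C@H]1[C@]2(C)CCC[C@](C)(CO)[C@H]2[C@H](O[Si](C)(C)C(C)(C)C)C[C@]1(C)O[Si](CC)(CC)CC | intermediate
20 | 12-iodide of 19 (18-OH free) | ICC[C@H]1[C@]2(C)CCC[C@](C)(CO)[C@H]2[C@H](O[Si](C)(C)C(C)(C)C)C[C@]1(C)O[Si](CC)(CC)CC | intermediate
21 | chloroprene (2-chlorobuta-1,3-diene) | C=CC(Cl)=C | starting material
22 | buta-1,3-dien-2-ylmagnesium chloride (not isolated) | C=CC(=C)[Mg]Cl | intermediate
23 | ent-6α-(tert-butyldimethylsilyloxy)-8α-(triethylsilyloxy)labda-13(16),14-dien-18-ol | C=CC(=C)CC[C@H]1[C@]2(C)CCC[C@](C)(CO)[C@H]2[C@H](O[Si](C)(C)C(C)(C)C)C[C@]1(C)O[Si](CC)(CC)CC | intermediate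
24 | ent-labda-13(16),14-diene-6α,8α,18-triol | C=CC(=C)CC[C@H]1[C@]2(C)CCC[C@](C)(CO)[C@H]2[C@H](O)C[C@]1(C)O | intermediate
25 | ent-18-(tert-butyldimethylsilyloxy)labda-13(16),14-diene-6α,8α-diol | C=CC(=C)CC[C@H]1[C@]2(C)CCC[C@](C)(CO[Si](C)(C)C(C)(C)C)[C@H]2[C@H](O)C[C@]1(C)O | intermediate
26 | ent-6α-acetoxy-18-(tert-butyldimethylsilyloxy)labda-13(16),14-dien-8α-ol | C=CC(=C)CC[C@H]1[C@]2(C)CCC[C@](C)(CO[Si](C)(C)C(C)(C)C)[C@H]2[C@H](OC(C)=O)C[C@]1(C)O | intermediate
27 | ent-6α-acetoxylabda-13(16),14-diene-8α,18-diol (6-OAc and 8-OH equatorial, C18 CH2OH equatorial on C4) | C=CC(=C)CC[C@H]1[C@]2(C)CCC[C@](C)(CO)[C@H]2[C@H](OC(C)=O)C[C@]1(C)O | target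

**Step count and risk**

Total step count: 22. Longest linear sequence: 22 steps (1 → 27); 14 and 21 enter as purchased building blocks.

Three steps most likely to fail:

Step 14 (key step). What may go wrong: the ketyl may be reduced on to the open-chain secondary alcohol, the enoate may be reduced or dimerised, and facial control at C8 may erode because the methyl must go axial beside the C10 methyl. The fallback sets out from 16 and comes back at 18. It makes the C8 radical by hydrogen-atom transfer instead of from a ketyl. Kinetic enolisation of the methyl ketone with in-situ silylation (LiN(SiMe3)2, Et3SiCl, THF, −78 °C) should give the terminal triethylsilyl enol ether F1. Iron-hydride olefin–olefin reductive coupling (Fe(acac)3, PhSiH3, EtOH, 60 °C) then puts a hydrogen atom on the enol ether CH2. The α-silyloxy C8 radical should close 6-exo onto C9 through the same ring-A-anchored chair with the bulky silyloxy group equatorial, giving the C8 triethylsilyl ether 18 directly.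

Step 7. What may go wrong: silylation of an axial hydroxyl flanked by two syn-axial methyls may stall, and forcing it may cost the acetate or cause elimination. The fallback sets out from 6 and comes back at 9. After the ZnI2 rearrangement the ketone 7 is isolated and converted with TBSOTf and Et3N into the conjugated 6-(tert-butyldimethylsilyloxy)abieta-6,8,11,13-tetraen-18-yl acetate F2, so silicon is placed on a flat enol oxygen. Hydrogenation (H2, Pd/C, EtOAc) should add from the open α-face and leave the silyloxy group β, which is 9.

Step 18. What may go wrong: formation of the dienyl Grignard reagent may be erratic or accompanied by polymerisation, and coupling may be slow beside the magnesium alkoxide at O18, so the iodide is reduced or eliminated. The fallback sets out from 20 and comes back at 23. Alkylation of LiC≡CH·H2NCH2CH2NH2 in DMSO at rt should give the terminal alkyne (6R)-6-(tert-butyldimethylsilyloxy)-8-(triethylsilyloxy)-15,16-dinor-ent-labd-13-yn-18-ol F3. Enyne cross-metathesis with ethylene (1 atm, second-generation Grubbs catalyst, CH2Cl2, rt) then converts the alkyne into the 2-substituted buta-1,3-diene 23.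

**Further compounds**

F1 | step 14 | terminal triethylsilyl enol ether of 16 (C8=C17) | CC(C)(C)OC(=O)/C=C/[C@]1(C)CCC[C@](C)(C(=O)OC)[C@H]1[C@H](O[Si](C)(C)C(C)(C)C)CC(=C)O[Si](CC)(CC)CC
F2 | step 7 | 6-(tert-butyldimethylsilyloxy)abieta-6,8,11,13-tetraen-18-yl acetate | CC(=O)OC[C@]1(C)CCC[C@](C)(c2ccc(C(C)C)cc23)[C@H]1C(O[Si](C)(C)C(C)(C)C)=C3
F3 | step 18 | (6R)-6-(tert-butyldimethylsilyloxy)-8-(triethylsilyloxy)-15,16-dinor-ent-labd-13-yn-18-ol | C#CCC[C@H]1[C@]2(C)CCC[C@](C)(CO)[C@H]2[C@H](O[Si](C)(C)C(C)(C)C)C[C@]1(C)O[Si](CC)(CC)CC
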